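**Plan**

- Retrosynthesis: the aryl ester and the oxygens at C6, C8 and C9 are removed to reach the C8=C9 enone. C7–C8 and C8–C9 are then cut, which takes out the methyl-bearing C8 and rejoins C7–C9 to give a trans-hydrindan-7-one. That ring is opened at C6=C7 (metathesis), and C4–isopropyl, C5–C6 and C1–C10 are cut back to 3-methylcyclopent-2-en-1-one.
- Enabling feature: in the seven-membered ring, the segment C7(=O)–C8(CH3)–C9 is the C7–C9 bond of a cyclohexanone with one CH3-bearing carbon spliced in. A C7=C9 silyl enol ether plus a chloro(methyl)carbenoid therefore delivers it.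
- Forward order: the five-membered ring is present from the start, the six-membered ring is closed by olefin metathesis, and the seven-membered ring arises by one-carbon expansion. C8/C9 and then C6 are oxygenated, and the C6 hydroxyl is acylated last.
- Stereochemistry: C1 from ligand-controlled conjugate addition; C5 from enolate allylation anti to the C1 chain (hence the trans fusion); C4 from addition anti to the allyl group; C8/C9 from osmylation anti to the angular methyl; C6 from α-face enolate oxidation.

Key step: step 9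

Atom labels used throughout: C1 = CH3-bearing ring-fusion carbon, C2/C3 = five-ring CH2, C4 = isopropyl carbinol, C5 = ring-fusion CH, then C6 (acyloxy), C7 (C=O), C8 (C(CH3)OH), C9 (CHOH), C10 (CH2) round the larger ring; β is the face of the C1 methyl. Earlier intermediates keep these labels.

Assumption: 5-bromo-2-methylpent-2-ene and 4-(methoxymethoxy)benzoic acid are purchased, and the antipode of the chiral carbene ligand in step 2 is the one that delivers the 3S ketone.

**Route**

Step 1
Reactants: 1 5-bromo-2-methylpent-2-ene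
Product: 2 (4-methylpent-3-en-1-yl)magnesium bromide
Conditions: Mg turnings, I2 (cat.), Et2O, rt → 35 °C; used as titrated solution
Reagents that add atoms: magnesium, [Mg]
Why: Grignard formation by insertion of magnesium into the primary C–Br bond, with the trisubstituted alkene inert.

Step 2
Reactants: 3 3-methylcyclopent-2-en-1-one; 2 (4-methylpent-3-en-1-yl)magnesium bromide; 4 allyl bromide
Product: 6 (2R,3S)-3-methyl-3-(4-methylpent-3-en-1-yl)-2-(prop-2-en-1-yl)cyclopentan-1-one, via bromomagnesium enolate 5 (not isolated)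
Conditions: Cu(OTf)2 (3 mol %), C2-symmetric chiral imidazolinium salt (carbene precursor, 4 mol %), Et2O, −30 °C; then 4, DMPU, THF, −30 °C → rt
Reagents that add atoms: none
Why: Copper-catalysed asymmetric conjugate addition of the Grignard reagent sets the quaternary C1 under ligand control, and the regiodefined enolate 5 should be C-allylated anti to the longer C1 chain (tandem conjugate addition–enolate alkylation), so that allyl ends cis to methyl as the trans ring fusion requires.

Step 3
Reactants: 6 (2R,3S)-3-methyl-3-(4-methylpent-3-en-1-yl)-2-(prop-2-en-1-yl)cyclopentan-1-one; 7 isopropylmagnesium chloride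
Product: 8 (1R,2R,3S)-3-methyl-3-(4-methylpent-3-en-1-yl)-1-(propan-2-yl)-2-(prop-2-en-1-yl)cyclopentan-1-ol
Conditions: anhydrous CeCl3 (1.5 equiv), 7, THF, −78 → 0 °C; aq. NH4Cl
Reagents that add atoms: none
Why: Cerium-mediated Grignard 1,2-addition suppresses enolisation and β-hydride reduction of the hindered ketone, and the nucleophile should enter trans to the adjacent allyl group to give the 4β-hydroxyl with the isopropyl group α.

Step 4
Reactants: 8 (1R,2R,3S)-3-methyl-3-(4-methylpent-3-en-1-yl)-1-(propan-2-yl)-2-(prop-2-en-1-yl)cyclopentan-1-ol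
Product: 9 (1R,2R,3S)-3-methyl-3-(4-methylpent-3-en-1-yl)-1-(propan-2-yl)-2-[(E)-prop-1-en-1-yl]cyclopentan-1-ol
Conditions: RuHCl(CO)(PPh3)3 (5 mol %), toluene, 80 °C
Reagents that add atoms: none
Why: Ruthenium-hydride olefin isomerisation should move only the monosubstituted allyl double bond into the propenyl position, because the trisubstituted alkene of the C1 chain (chosen for this reason) inserts far more slowly; the E/Z outcome is irrelevant.

Step 5
Reactants: 9 (1R,2R,3S)-3-methyl-3-(4-methylpent-3-en-1-yl)-1-(propan-2-yl)-2-[(E)-prop-1-en-1-yl]cyclopentan-1-ol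
Product: 10 (1R,3aS,7aR)-3a-methyl-1-(propan-2-yl)-2,3,3a,4,5,7a-hexahydro-1H-inden-1-ol
Conditions: second-generation Grubbs catalyst RuCl2(=CHPh)(PCy3)(H2IMes) (5 mol %), CH2Cl2, 40 °C
Reagents that add atoms: none
Why: Ring-closing olefin metathesis joins C6 and C7 with loss of volatile 2-methylbut-2-ene, and the trans relationship of the two arms fixed in step 2 becomes the trans ring fusion.

Step 6
Reactants: 10 (1R,3aS,7aR)-3a-methyl-1-(propan-2-yl)-2,3,3a,4,5,7a-hexahydro-1H-inden-1-ol
Product: 12 (1R,3aS,6S,7aR)-3a-methyl-1-(propan-2-yl)octahydro-1H-indene-1,6-diol, via B-alkyl-9-BBN adduct 11 (not isolated)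
Conditions: 9-BBN (3 equiv), THF, 65 °C; then NaOH, H2O2, H2O, 0 °C → rt
Reagents that add atoms: 9-borabicyclo[3.3.1]nonane, B1C2CCCC1CCC2 (boron unit of 11); hydrogen peroxide, OO (C7 oxygen of 12)
Why: Hydroboration–oxidation with the bulky dialkylborane should place boron on C7, the olefinic carbon remote from the congested C5/C4 region, and oxidation with retention gives the C7 alcohol, whose configuration (expected α, anti to the angular methyl) is erased in step 7.

Step 7
Reactants: 12 (1R,3aS,6S,7aR)-3a-methyl-1-(propan-2-yl)octahydro-1H-indene-1,6-diol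
Product: 13 (3R,3aR,7aR)-3-hydroxy-7a-methyl-3-(propan-2-yl)octahydro-5H-inden-5-one
Conditions: Dess–Martin periodinane, NaHCO3, CH2Cl2, rt
Reagents that add atoms: none
Why: Dess–Martin oxidation converts the secondary alcohol into the C7 ketone, while the tertiary carbinol cannot be oxidised.

Step 8
Reactants: 13 (3R,3aR,7aR)-3-hydroxy-7a-methyl-3-(propan-2-yl)octahydro-5H-inden-5-one
Product: 14 (3R,3aR,7aR)-7a-methyl-3-(propan-2-yl)-3,5-bis(trimethylsilyloxy)-2,3,3a,4,7,7a-hexahydro-1H-indene
Conditions: Me3SiOTf (2.5 equiv), Et3N, CH2Cl2, 0 °C → rt, prolonged stirring; used without chromatography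
Reagents that add atoms: trimethylsilyl trifluoromethanesulfonate, C[Si](C)(C)OS(=O)(=O)C(F)(F)F
Why: Silyl triflate/amine silylation caps the tertiary alcohol and gives the thermodynamic silyl enol ether, which should settle at C7=C9 because a ring double bond next to the trans fusion would flatten an already strained junction and C6 is the more hindered α-carbon.

Step 9
Reactants: 14 (3R,3aR,7aR)-7a-methyl-3-(propan-2-yl)-3,5-bis(trimethylsilyloxy)-2,3,3a,4,7,7a-hexahydro-1H-indene; 15 1,1-dichloroethane
Product: 17 4β-(trimethylsilyloxy)-5αH-dauc-8-en-7-one, via chloro(methyl)cyclopropane adduct 16 (not isolated)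
Conditions: 15 (excess), n-BuLi, Et2O, −40 → 0 °C; then toluene, Et3N (cat.), 110 °C
Reagents that add atoms: none
Why: n-BuLi deprotonates 15 to 1,1-dichloroethyllithium, a chloro(methyl)carbenoid that adds in a concerted [2+1] fashion to the electron-rich C7=C9 enol ether (the only alkene in 14), forming C7–C8 and C8–C9 in cyclopropane 16. On heating, chloride ionises with disrotatory cleavage of the shared C7–C9 bond to a 2-silyloxyallyl cation, which loses Me3SiCl to give the 2-methyl enone; the closest known reaction is the halocarbene ring expansion of cyclic silyl enol ethers to 2-substituted cycloalk-2-enones. The three-membered ring closes by [2+1] addition, and the seven-membered ring arises by scission of the bicyclo[4.1.0] bridge bond, not by end-to-end closure. No lasting stereocentre is made, since C8 and C9 finish as sp2 carbons and both faces of the enol ether converge, while C1, C4 and C5 are untouched. The step needs the enol ether toward C9 (secured in step 8 by the trans fusion) and a chloride lying over the six-membered ring for the allowed opening, which the adduct with methyl on the outer face provides.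

Step 10
Reactants: 17 4β-(trimethylsilyloxy)-5αH-dauc-8-en-7-one
Product: 18 8α,9α-dihydroxy-4β-(trimethylsilyloxy)-5αH-daucan-7-one
Conditions: OsO4 (5 mol %), NMO, acetone/H2O, rt; aq. Na2SO3
Reagents that add atoms: osmium tetroxide, O=[Os](=O)(=O)=O (both oxygens); N-methylmorpholine N-oxide, C[N+]1([O-])CCOCC1, and water, O (turn the osmium over)
Why: Catalytic osmium tetroxide syn-dihydroxylation of the trisubstituted enone alkene should occur on the α face, away from the angular C1 methyl that screens the β side of C9, setting C8 (α-OH, β-CH3) and C9 (α-OH) together.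

Step 11
Reactants: 18 8α,9α-dihydroxy-4β-(trimethylsilyloxy)-5αH-daucan-7-one
Product: 19 8α,9α-(isopropylidenedioxy)-4β-(trimethylsilyloxy)-5αH-daucan-7-one
Conditions: 2,2-dimethoxypropane, PPTS (cat.), CH2Cl2, rt
Reagents that add atoms: 2,2-dimethoxypropane, COC(C)(C)OC
Why: Acid-catalysed acetonide formation ties up the cis-8,9-diol so that only C6 is oxygenated and acylated afterwards, under conditions mild enough for the tertiary silyl ether.

Step 12
Reactants: 19 8α,9α-(isopropylidenedioxy)-4β-(trimethylsilyloxy)-5αH-daucan-7-one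
Product: 21 6α-hydroxy-8α,9α-(isopropylidenedioxy)-4β-(trimethylsilyloxy)-5αH-daucan-7-one, via potassium enolate 20 (not isolated)
Conditions: KN(SiMe3)2, THF, −78 °C; then 2-(phenylsulfonyl)-3-phenyloxaziridine, −78 °C; aq. NH4Cl
Reagents that add atoms: potassium bis(trimethylsilyl)amide, C[Si](C)(C)[N-][Si](C)(C)C.[K+] (potassium of 20); 2-(phenylsulfonyl)-3-phenyloxaziridine, O=S(=O)(c1ccccc1)N1OC1c1ccccc1 (C6 oxygen of 21)
Why: Enolate oxidation with an N-sulfonyloxaziridine is regiospecific because C8 is quaternary, and the oxidant should approach C6 from the α face, anti to the angular methyl and to the C4 carbon on the β side, giving the 6α-alcohol.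

Step 13
Reactants: 21 6α-hydroxy-8α,9α-(isopropylidenedioxy)-4β-(trimethylsilyloxy)-5αH-daucan-7-one; 22 4-(methoxymethoxy)benzoic acid
Product: 24 8α,9α-(isopropylidenedioxy)-7-oxo-4β-(trimethylsilyloxy)-5αH-daucan-6α-yl 4-(methoxymethoxy)benzoate, via O-acylisourea 23 (not isolated)
Conditions: DCC, DMAP (cat.), CH2Cl2, 0 °C → rt
Reagents that add atoms: none
Why: Steglich esterification acylates the only free hydroxyl with retention at C6, under conditions too mild to epimerise the α-acyloxy ketone.

Step 14
Reactants: 24 8α,9α-(isopropylidenedioxy)-7-oxo-4β-(trimethylsilyloxy)-5αH-daucan-6α-yl 4-(methoxymethoxy)benzoate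
Product: 25 4β,8α,9α-trihydroxy-7-oxo-5αH-daucan-6α-yl 4-hydroxybenzoate
Conditions: 2 M aq. HCl, THF, rt → 40 °C
Reagents that add atoms: none
Why: Aqueous acid hydrolysis should remove the isopropylidene ketal, the tertiary trimethylsilyl ether and the methoxymethyl aryl ether in one operation, while the aryl ester and the tertiary carbinols tolerate dilute acid at moderate temperature.

**Compound list**

1 | 5-bromo-2-methylpent-2-ene | CC(C)=CCCBr | starting material
2 | (4-methylpent-3-en-1-yl)magnesium bromide | CC(C)=CCC[Mg]Br | intermediate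
3 | 3-methylcyclopent-2-en-1-one | CC1=CC(=O)CC1 | starting material
4 | allyl bromide | C=CCBr | starting material
5 | bromomagnesium (S)-3-methyl-3-(4-methylpent-3-en-1-yl)cyclopent-1-en-1-olate | CC(C)=CCC[C@@]1(C)CCC(O[Mg]Br)=C1 | intermediate (not isolated)
6 | (2R,3S)-3-methyl-3-(4-methylpent-3-en-1-yl)-2-(prop-2-en-1-yl)cyclopentan-1-one | C=CC[C@H]1C(=O)CC[C@]1(C)CCC=C(C)C | intermediate
7 | isopropylmagnesium chloride | CC(C)[Mg]Cl | starting material
8 | (1R,2R,3S)-3-methyl-3-(4-methylpent-3-en-1-yl)-1-(propan-2-yl)-2-(prop-2-en-1-yl)cyclopentan-1-ol | CC(C)[C@]1(O)CC[C@](C)(CCC=C(C)C)[C@H]1CC=C | intermediate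
9 | (1R,2R,3S)-3-methyl-3-(4-methylpent-3-en-1-yl)-1-(propan-2-yl)-2-[(E)-prop-1-en-1-yl]cyclopentan-1-ol | CC(C)[C@]1(O)CC[C@](C)(CCC=C(C)C)[C@H]1/C=C/C | intermediate
10 | (1R,3aS,7aR)-3a-methyl-1-(propan-2-yl)-2,3,3a,4,5,7a-hexahydro-1H-inden-1-ol (trans-fused, C6=C7) | CC(C)[C@]1(O)CC[C@]2(C)CCC=C[C@H]21 | intermediate
11 | B-alkyl-9-borabicyclo[3.3.1]nonane adduct of 10 (boron on C7, α face; C4 hydroxyl drawn free) | CC(C)[C@]1(O)CC[C@]2(C)CC[C@H](B3C4CCCC3CCC4)C[C@H]21 | intermediate (not isolated)
12 | (1R,3aS,6S,7aR)-3a-methyl-1-(propan-2-yl)octahydro-1H-indene-1,6-diol (trans-fused, 4β,7α-diol) | CC(C)[C@]1(O)CC[C@]2(C)CC[C@H](O)C[C@H]21 | intermediate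
13 | (3R,3aR,7aR)-3-hydroxy-7a-methyl-3-(propan-2-yl)octahydro-5H-inden-5-one (trans-fused) | CC(C)[C@]1(O)CC[C@]2(C)CCC(=O)C[C@H]21 | intermediate
14 | (3R,3aR,7aR)-7a-methyl-3-(propan-2-yl)-3,5-bis(trimethylsilyloxy)-2,3,3a,4,7,7a-hexahydro-1H-indene (trans-fused, C7=C9 enol ether) | CC(C)[C@]1(O[Si](C)(C)C)CC[C@]2(C)CC=C(O[Si](C)(C)C)C[C@H]21 | intermediate
15 | 1,1-dichloroethane | CC(Cl)Cl | starting material
16 | 8-chloro-4β,7-bis(trimethylsilyloxy)-7,9-cyclo-5αH-daucane (cyclopropane adduct, mixture at C7/C8/C9) | CC(C)[C@]1(O[Si](C)(C)C)CC[C@]2(C)CC3C(C)(Cl)C3(O[Si](C)(C)C)C[C@H]21 | intermediate (not isolated)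
17 | 4β-(trimethylsilyloxy)-5αH-dauc-8-en-7-one | CC(C)[C@]1(O[Si](C)(C)C)CC[C@]2(C)CC=C(C)C(=O)C[C@H]21 | intermediate
18 | 8α,9α-dihydroxy-4β-(trimethylsilyloxy)-5αH-daucan-7-one | CC(C)[C@]1(O[Si](C)(C)C)CC[C@]2(C)C[C@H](O)[C@](C)(O)C(=O)C[C@H]21 | intermediate
19 | 8α,9α-(isopropylidenedioxy)-4β-(trimethylsilyloxy)-5αH-daucan-7-one | CC(C)[C@]1(O[Si](C)(C)C)CC[C@]2(C)C[C@@H]3OC(C)(C)O[C@]3(C)C(=O)C[C@H]21 | intermediate
20 | potassium C6=C7 enolate of 19 | CC(C)[C@]1(O[Si](C)(C)C)CC[C@]2(C)C[C@@H]3OC(C)(C)O[C@]3(C)C(O[K])=C[C@H]21 | intermediate (not isolated)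
21 | 6α-hydroxy-8α,9α-(isopropylidenedioxy)-4β-(trimethylsilyloxy)-5αH-daucan-7-one | CC(C)[C@]1(O[Si](C)(C)C)CC[C@]2(C)C[C@@H]3OC(C)(C)O[C@]3(C)C(=O)[C@H](O)[C@H]21 | intermediate
22 | 4-(methoxymethoxy)benzoic acid | COCOc1ccc(cc1)C(=O)O | starting material
23 | O-[4-(methoxymethoxy)benzoyl]-N,N'-dicyclohexylisourea | COCOc1ccc(cc1)C(=O)OC(=NC1CCCCC1)NC1CCCCC1 | intermediate (not isolated)
24 | 8α,9α-(isopropylidenedioxy)-7-oxo-4β-(trimethylsilyloxy)-5αH-daucan-6α-yl 4-(methoxymethoxy)benzoate | CC(C)[C@]1(O[Si](C)(C)C)CC[C@]2(C)C[C@@H]3OC(C)(C)O[C@]3(C)C(=O)[C@H](OC(=O)c4ccc(OCOC)cc4)[C@H]21 | intermediate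
25 | 4β,8α,9α-trihydroxy-7-oxo-5αH-daucan-6α-yl 4-hydroxybenzoate (CNP0241001.1) | CC(C)[C@]1(O)CC[C@]2(C)C[C@H](O)[C@](C)(O)C(=O)[C@H](OC(=O)c3ccc(O)cc3)[C@H]21 | target

**Step count and risks**

Total step count: 14. Longest linear sequence: 14 steps (1 → 25); 13 from 3.

Steps most likely to fail:

1. Step 9. The carbenoid can add with chloride on either side of the new three-membered ring, and only the adduct whose chloride lies over the six-membered ring can ionise with the allowed inward disrotation, so part of the material may stall at the cyclopropane stage. The lithium reagent may also strip the enol silyl group before cyclopropanation. The fallback sets out from 14. Dibromocarbene (CHBr3, KOt-Bu, pentane, −20 °C) should give the 8,8-dibromo-8-demethyl-4β,7-bis(trimethylsilyloxy)-7,9-cyclo-5αH-daucane F1, in which one bromide necessarily sits on the reactive side. Warming in toluene with pyridine should open it, with loss of Me3SiBr, to 8-bromo-8-demethyl-4β-(trimethylsilyloxy)-5αH-dauc-8-en-7-one F2. Suzuki–Miyaura methylation (MeB(OH)2, Pd(OAc)2, SPhos, K3PO4, toluene, 80 °C) then installs the C8 methyl and rejoins the route at 17.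

2. Step 2. Enantiofacial control in the copper-catalysed Grignard addition may be insufficient on a five-membered enone, and the allylation may discriminate poorly between methyl and the chain or be slow on the hindered magnesium enolate. The fallback sets out from 2. Addition to commercial 3-ethoxycyclopent-2-en-1-one followed by acidic work-up (1,2-addition, hydrolysis and transposition) gives 3-(4-methylpent-3-en-1-yl)cyclopent-2-en-1-one F3. Copper-catalysed asymmetric conjugate addition of AlMe3 (Cu(OTf)2, chiral carbene ligand, Et2O, −30 °C) with trapping of the aluminium enolate by Me3SiOTf gives (S)-trimethyl{[3-methyl-3-(4-methylpent-3-en-1-yl)cyclopent-1-en-1-yl]oxy}silane F4. Palladium-catalysed allylation of F4 (diallyl carbonate, Bu4N[Ph3SiF2], Pd2(dba)3, (S)-t-BuPHOX or its antipode, THF, rt), with the ligand chosen to reinforce attack anti to the chain, rejoins the route at 6.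

3. Step 12. The oxidant may approach the C6 enolate carbon from the β face and give the C6 epimer. The fallback sets out from 19. The product of β-face oxidation, 6β-hydroxy-8α,9α-(isopropylidenedioxy)-4β-(trimethylsilyloxy)-5αH-daucan-7-one F5, is not acylated with retention but esterified with inversion under Mitsunobu conditions with acid 22 (PPh3, DIAD, toluene, 0 °C → rt). This rejoins the route at 24.

Further compounds
F1 | step 9 | 8,8-dibromo-8-demethyl-4β,7-bis(trimethylsilyloxy)-7,9-cyclo-5αH-daucane | CC(C)[C@]1(O[Si](C)(C)C)CC[C@]2(C)CC3C(Br)(Br)C3(O[Si](C)(C)C)C[C@H]21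
F2 | step 9 | 8-bromo-8-demethyl-4β-(trimethylsilyloxy)-5αH-dauc-8-en-7-one | CC(C)[C@]1(O[Si](C)(C)C)CC[C@]2(C)CC=C(Br)C(=O)C[C@H]21
F3 | step 2 | 3-(4-methylpent-3-en-1-yl)cyclopent-2-en-1-one | CC(C)=CCCC1=CC(=O)CC1
F4 | step 2 | (S)-trimethyl{[3-methyl-3-(4-methylpent-3-en-1-yl)cyclopent-1-en-1-yl]oxy}silane | CC(C)=CCC[C@@]1(C)CCC(O[Si](C)(C)C)=C1
F5 | step 12 | 6β-hydroxy-8α,9α-(isopropylidenedioxy)-4β-(trimethylsilyloxy)-5αH-daucan-7-one | CC(C)[C@]1(O[Si](C)(C)C)CC[C@]2(C)C[C@@H]3OC(C)(C)O[C@]3(C)C(=O)[C@@H](O)[C@H]21
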